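## Structural features

Dodoviscin J (15) is a flavone: benzene ring A is fused to the 4-pyranone ring C (a 4H-chromen-4-one), and aryl ring B is joined to C2 of ring C by a single C–C bond. Ring A carries free hydroxyls at C5 and C7, which with O1 make a 1,3,5-trioxygenated (phloroglucinol) pattern. Ring C carries a methoxy group at C3 beside the C4 carbonyl, and ring B carries a methoxy at C3', a free hydroxyl at C4' and a prenyl (3-methylbut-2-en-1-yl) chain at C5'. There is no stereocentre and no alkene geometry to control, because the prenyl terminus bears two identical methyl groups. The fragile parts are the prenyl alkene ortho to a free phenol (acid closes it to a 2,2-dimethylchroman, and strong heat or oxidants also attack it), the electron-rich ring A (oxidation, multiple acylation) and the chelated 5-OH/C4=O pair, which binds Lewis acids. The real difficulty is the oxygen pattern: two methyl ethers at fixed places (C3 and C3') beside three free phenols, which rules out a late selective methylation and calls for a plan without a long protecting-group sequence, and a prenyl chain that must arrive without cyclising. The key step exploits two facts: ring A is the symmetric triol whose three ring carbons are equivalent, and C4, C3 (with its methoxy group) and C2 (with ring B) form a 1,3-dielectrophile in the shape of a β-keto ester. Joining the two forms C4–C4a and O1–C2 and closes ring C with every oxygen already in its final state.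

## Logic of the disconnections

15 ⇒ 14. The C2''=C3'' double bond of the side chain is cut, leaving a terminal allyl group; the isopropylidene end comes from 2-methyl-2-butene by cross-metathesis. The reason is that a prenyl group ortho to a free phenol is unlikely to survive the hot melt of the ring-forming step, whereas an allyl group should. The gain is a side chain that can be installed by a [3,3] shift from oxygen. The demand is a metathesis catalyst that works on a free triphenol without moving the allyl double bond into conjugation.

14 ⇒ 10 + 11. Two bonds of ring C are cut, C4–C4a and O1–C2. This is the cut of greatest simplification: it separates the purchasable, symmetric 11 from a three-carbon unit that already carries the C3 methoxy group and ring B. No oxygen has to be protected or methylated afterwards. The demand is that acylation at carbon and closure to the chromone win over closure to the isomeric coumarin and over multiple acylation, and that the free phenol and the allyl group of 10 tolerate about 240 °C.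

10 ⇒ 6 + 7. The bond between the ketone carbon and the methoxy-bearing carbon of 10 is cut (crossed ester condensation), which leads to an aryl methyl ester and 7 as its lithium enolate 8. The aryl ester must be a real electrophile. With a free para hydroxyl it would be a lithium phenoxide, in effect a vinylogous carboxylate, and self-condensation of 7 would take over. The phenol is therefore silylated while the C–C bond is made (6, giving 9) and the silyl group is removed in the same flask, so that 10 enters the melt with its phenol free. Using the O-allyl group of 3 as the mask and rearranging afterwards was set aside, because it would expose a β-keto ester to about 200 °C with no partner to trap the ketene.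

6 ⇒ 5. The O–Si bond is cut. The demand is only that a phenol flanked by a methoxy and an allyl group can be silylated, which a small chlorosilane in DMF should manage.

5 ⇒ 3. The C5–CH2 bond of the allyl group is cut and the allyl group is returned to the phenolic oxygen (retro-Claisen rearrangement). The gain is that C-allylation becomes a simple O-allylation. Regiochemistry is secure because only one ortho position carries hydrogen and the para position is blocked by the ester.

3 ⇒ 1 + 2. The O–allyl bond is cut, giving two bulk chemicals. The forward step is an ordinary phenol alkylation.

## Other disconnections considered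

Alternative 1: Ring B itself is cut at C2'–C3' and C5'–C6', back to 1-methoxy-6-methylhept-5-en-2-one A1 and ethyl diformylacetate A2. In the forward direction aqueous NaOH would condense both α-carbons of A1 with the two formyl groups of A2 and aromatise the product to ethyl 4-hydroxy-3-methoxy-5-prenylbenzoate A3.
- In its favour: every substituent of ring B is carried by a defined carbon of A1 or A2, so the substitution pattern is fixed by construction. The prenyl group is in place without a metal-catalysed step, and no late reaction on a polyphenol is needed. On these points it equals or betters the chosen plan.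
- Against it: it only builds the part of the molecule that can be bought as 1. A3 is simply the prenyl, ethyl-ester counterpart of 5 and still needs the ester condensation and a ring C closure. With the prenyl group already present, the thermal annulation becomes unsafe, so a milder and longer ring C synthesis with a protected ring A would be needed. A2 is a base-sensitive trialdehyde equivalent prone to deformylation, the double condensation has to engage an α-methoxy carbon, and A1 must first be made in about two steps.
- Comparison: on structure the two plans reach the same kind of benzoate. On mechanism the [3,3] shift of the chosen plan is intrinsically regiospecific, while the double aldol aromatisation has more ways to stall. On step count it is about level up to the benzoate (A3 saves the metathesis step), but it is longer overall once ring C has to be made gently.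

Alternative 2: Ring A is cut at C4a–C5, back to the open-chain methyl (8Z)-8-methoxy-9-[3-methoxy-4-(methoxymethoxy)-5-prenylphenyl]-3,5,7-trioxonon-8-enoate A4. In the forward direction Mg(OMe)2 in methanol would fold A4 by attack of C6 on the ester carbon to give the acylphloroglucinol (Z)-2-methoxy-3-[3-methoxy-4-(methoxymethoxy)-5-prenylphenyl]-1-(2,4,6-trihydroxyphenyl)prop-2-en-1-one A5.
- In its favour: the conditions are mild (no melt), the prenyl group can be carried from the start, and magnesium chelation should steer the chain to Claisen folding. On thermal load and on avoiding metathesis it is better than the chosen plan.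
- Against it: it spends its key step on making ring A, which is the cheapest part of the target (11). A4 needs polyanion chemistry and can also fold by aldol closure to a resorcylate or lactonise to a pyranone. A5 still lacks the O1–C2 bond and is one oxidation level short, so an oxidative closure in the presence of a prenyl alkene and an electron-rich triol would follow, and then acid removal of the acetal next to the prenyl group.
- Comparison: on structure the chosen annulation delivers both ring C bonds at the final oxidation level in one step. On mechanism both rest on acylation of a carbon nucleophile (ionic enolate against thermal ketene), and the alternative is the gentler. On step count it would be longer by several steps. Neither plan has a stereochemical problem.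

Alternative 3: Ring A is cut at C5–C6, C7–C8 and C4a–C5, back to 2-(2-diazoacetyl)-5-methoxy-6-[3-methoxy-5-prenyl-4-(triisopropylsilyloxy)phenyl]-4H-pyran-4-one A6 and (triisopropylsilyloxy)acetylene A7. In the forward direction photochemical Wolff rearrangement of A6 would give a ketene whose vinyl part is the pyranone C=C. [2+2] addition of A7, 4π ring opening and 6π closure onto C4a would then give the bis(triisopropylsilyl) ether A8, which is 15 carrying one silyl group on the C7 oxygen and one on the ring B phenol oxygen. Fluoride would then convert A8 into 15.
- In its favour: three C–C bonds form in one convergent operation, the oxygen positions follow from the polarity of ketene and ynol ether, the 5-OH and the 7-oxygen emerge differentiated in A8, and the thermal load is low. For an unsymmetrical ring A this regiocontrol would be a real advantage over the chosen plan.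
- Against it: A6 is a fully substituted pyranone whose preparation (aryl–pyranone coupling, acid activation, diazo ketone formation) would exceed the length of the whole chosen route. The 4-pyranone chromophore has photochemistry of its own, the ketene or a stray carbene may engage the prenyl alkene, and diazo handling adds hazard. The differentiation of the 5- and 7-oxygens in A8 is of no use for this target, and A8 still needs a desilylation step.
- Comparison: on structure the symmetry of ring A makes the extra regiocontrol unnecessary here. On mechanism the pericyclic cascade to A8 has more points of failure than a two-bond condensation. On step count the chosen plan is clearly shorter.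

Key step: step 5

Remark on the chemistry: 10 is taken into the melt with its ring B phenol free; that phenol is masked as a silyl ether only during the ester condensation, because a lithium phenoxide para to the ester would switch off its electrophilicity.

## Route

Step 1
Reactants: 1 methyl vanillate (methyl 4-hydroxy-3-methoxybenzoate); 2 allyl bromide
Product: 3 methyl 4-(allyloxy)-3-methoxybenzoate
Conditions: K2CO3, acetone, reflux
Reagents that add atoms: none
Why: Williamson ether synthesis; the phenoxide of 1 is the only nucleophile and the allylic bromide is a reactive SN2 partner, while the methyl ester is inert to carbonate in acetone.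

Step 2
Reactants: 3 methyl 4-(allyloxy)-3-methoxybenzoate
Product: 5 methyl 3-allyl-4-hydroxy-5-methoxybenzoate, via ortho-dienone 4 (not isolated)
Conditions: PhNEt2, 200 °C, Ar
Reagents that add atoms: none
Why: Aromatic Claisen rearrangement; the [3,3] shift to the only hydrogen-bearing ortho carbon gives dienone 4, which tautomerises to the phenol, while a shift to the methoxy-bearing carbon cannot tautomerise and should revert, and the para position is blocked by the ester.

Step 3
Reactants: 5 methyl 3-allyl-4-hydroxy-5-methoxybenzoate
Product: 6 methyl 3-allyl-4-[(tert-butyldimethylsilyl)oxy]-5-methoxybenzoate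
Conditions: TBSCl, imidazole, DMF, rt
Reagents that add atoms: tert-butyldimethylsilyl chloride (TBSCl), CC(C)(C)[Si](C)(C)Cl
Why: Silylation of a phenol through the N-silylimidazolium species; the phenol is flanked on both sides but acidic, and DMF should drive the reaction, giving an ether that is inert to amide bases and ester enolates at low temperature.

Step 4
Reactants: 6 methyl 3-allyl-4-[(tert-butyldimethylsilyl)oxy]-5-methoxybenzoate; 7 ethyl methoxyacetate
Product: 10 ethyl 3-(3-allyl-4-hydroxy-5-methoxyphenyl)-2-methoxy-3-oxopropanoate (racemic), via lithium ester enolate 8 (not isolated), via silyl keto ester 9 (not isolated)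
Conditions: 7 (3 equiv), LiN(iPr)2 (3.3 equiv), THF, −78 °C; add 6, −78 → 0 °C; AcOH then Bu4NF, 0 °C → rt
Reagents that add atoms: none
Why: Crossed Claisen ester condensation; fully pre-formed enolate 8 adds to the non-enolisable aryl ester, loss of methoxide and deprotonation of the acidic β-keto ester 9 by excess base pull the equilibrium over, and the silyl ether keeps the ester electrophilic. Acetic acid-buffered fluoride then cleaves the aryl silyl ether (activated by the para ketone) in the same flask without retro-Claisen cleavage; the C2 centre is racemic and enolisable, which is irrelevant.

Step 5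
Reactants: 10 ethyl 3-(3-allyl-4-hydroxy-5-methoxyphenyl)-2-methoxy-3-oxopropanoate; 11 phloroglucinol (benzene-1,3,5-triol, anhydrous, 3 equiv)
Product: 14 2-(3-allyl-4-hydroxy-5-methoxyphenyl)-5,7-dihydroxy-3-methoxy-4H-chromen-4-one, via aroyl(methoxy)ketene 12 (not isolated), via C-acylphloroglucinol diketone 13 (not isolated)
Conditions: neat melt, 240 °C, N2 stream, about 1 h; then EtOAc/water partition
Reagents that add atoms: none
Why: Mentzer-type thermal pyrone annulation, the known acid-free melt condensation of phenols with β-keto esters to chromones (the same class as the thermal synthesis of 5,7-dihydroxyflavones from aroylacetates, with the α-methoxy group as an added substituent on the central carbon). On heating, 10 should lose ethanol through its enol to give ketene 12, which acylates a ring carbon of 11 directly or by O-acylation and thermal acyl shift, forming C4–C4a in the chelated diketone 13. An ortho hydroxyl of 13 then adds to the aryl ketone carbonyl in a 6-exo-trig closure and the hemiketal loses water, forming O1–C2 and the C2=C3 double bond of ring C, while the gas stream removes ethanol and water. No stereocentre results, since the racemic carbon of 10 and the transient hemiketal carbon both become sp2. Chromone should prevail over coumarin because, without a Brønsted or Lewis acid, the aryl ketone (deactivated by the para hydroxyl of ring B) is too weak an electrophile for Pechmann-type C–C bond formation, whereas the ketene carbon is not. No regiochemical question arises on ring A because the three ring carbons of 11 are equivalent, and a second acylation is held back by the excess of 11 and by the deactivation of ring A once it is acylated and chelated. Esters formed at phenolic oxygens, including the hindered ring B phenol, should revert to 12 at this temperature, whereas cyclodehydration of 13 is a sink. The terminal allyl group has no easy acid-free thermal pathway at 240 °C (it was itself made at 200 °C in step 2), which is why it stands in for the prenyl group.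

Step 6
Reactants: 14 2-(3-allyl-4-hydroxy-5-methoxyphenyl)-5,7-dihydroxy-3-methoxy-4H-chromen-4-one
Product: 15 dodoviscin J, 5,7-dihydroxy-2-[4-hydroxy-3-methoxy-5-(3-methylbut-2-en-1-yl)phenyl]-3-methoxy-4H-chromen-4-one
Conditions: second-generation Grubbs catalyst RuCl2(H2IMes)(PCy3)(=CHPh) (5–10 mol %), 2-methyl-2-butene (large excess), CH2Cl2/EtOAc, 40 °C, sealed tube
Reagents that add atoms: 2-methyl-2-butene, CC=C(C)C
Why: Olefin cross-metathesis; the terminal allyl alkene exchanges its CH2 end for the isopropylidene end of the trisubstituted partner, driven by the excess of that partner and by loss of volatile propene, and the trisubstituted product does not re-enter the cycle. The catalyst tolerates free phenols and the chromone carbonyl, and no alkene geometry arises because the new terminus carries two methyl groups.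

## Compound list

1 | methyl vanillate (methyl 4-hydroxy-3-methoxybenzoate) | COC(=O)c1ccc(O)c(OC)c1 | starting material
2 | allyl bromide | C=CCBr | starting material
3 | methyl 4-(allyloxy)-3-methoxybenzoate | COC(=O)c1ccc(OCC=C)c(OC)c1 | intermediate
4 | methyl 3-allyl-5-methoxy-4-oxocyclohexa-1,5-diene-1-carboxylate (racemic ortho-dienone) | COC(=O)C1=CC(CC=C)C(=O)C(OC)=C1 | intermediate (not isolated)
5 | methyl 3-allyl-4-hydroxy-5-methoxybenzoate | COC(=O)c1cc(OC)c(O)c(CC=C)c1 | intermediate
6 | methyl 3-allyl-4-[(tert-butyldimethylsilyl)oxy]-5-methoxybenzoate | COC(=O)c1cc(OC)c(O[Si](C)(C)C(C)(C)C)c(CC=C)c1 | intermediate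
7 | ethyl methoxyacetate | CCOC(=O)COC | starting material
8 | lithium 1-ethoxy-2-methoxyethen-1-olate (lithium enolate of 7) | [Li+].CCOC([O-])=COC | intermediate (not isolated)
9 | ethyl 3-{3-allyl-4-[(tert-butyldimethylsilyl)oxy]-5-methoxyphenyl}-2-methoxy-3-oxopropanoate (racemic) | CCOC(=O)C(OC)C(=O)c1cc(OC)c(O[Si](C)(C)C(C)(C)C)c(CC=C)c1 | intermediate (not isolated)
10 | ethyl 3-(3-allyl-4-hydroxy-5-methoxyphenyl)-2-methoxy-3-oxopropanoate (racemic, enolisable centre) | CCOC(=O)C(OC)C(=O)c1cc(OC)c(O)c(CC=C)c1 | intermediate
11 | phloroglucinol (benzene-1,3,5-triol) | Oc1cc(O)cc(O)c1 | starting material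
12 | 3-(3-allyl-4-hydroxy-5-methoxyphenyl)-2-methoxy-3-oxoprop-1-en-1-one (aroyl(methoxy)ketene) | COC(=C=O)C(=O)c1cc(OC)c(O)c(CC=C)c1 | intermediate (not isolated)
13 | 1-(3-allyl-4-hydroxy-5-methoxyphenyl)-2-methoxy-3-(2,4,6-trihydroxyphenyl)propane-1,3-dione (racemic) | COC(C(=O)c1cc(OC)c(O)c(CC=C)c1)C(=O)c1c(O)cc(O)cc1O | intermediate (not isolated)
14 | 2-(3-allyl-4-hydroxy-5-methoxyphenyl)-5,7-dihydroxy-3-methoxy-4H-chromen-4-one | COc1cc(-c2oc3cc(O)cc(O)c3c(=O)c2OC)cc(CC=C)c1O | intermediate
15 | dodoviscin J | COc1cc(-c2oc3cc(O)cc(O)c3c(=O)c2OC)cc(CC=C(C)C)c1O | target

## Step count and least certain steps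

Total step count: 6. Longest linear sequence: 6 steps (1 → 3 → 5 → 6 → 10 → 14 → 15); 2, 7 and 11 enter as purchased materials.

Step 5 (key step).
- What may go wrong: the melt may drift into acylation at oxygen and oligomerisation through the ring B phenol, a second acylation of ring A, closure in the coumarin sense if traces of acid are present, or dimerisation of the ketene. The allyl double bond may also move into conjugation or add the neighbouring phenol. All of these are favoured by the high temperature the ethyl ester needs to release ethanol.
- Fallback (sets out from 11 and 5, returns at 14): a stepwise polar assembly of the same ring C bonds. 11 would be acylated with methoxyacetonitrile under Hoesch conditions (ZnCl2, HCl, Et2O, then hot water) to give 2-methoxy-1-(2,4,6-trihydroxyphenyl)ethan-1-one F1. Its two non-chelated hydroxyls would be capped (MOMCl, iPr2NEt, CH2Cl2) to give 1-[2-hydroxy-4,6-bis(methoxymethoxy)phenyl]-2-methoxyethan-1-one F2. In parallel, 5 would be converted in the same way into methyl 3-allyl-5-methoxy-4-(methoxymethoxy)benzoate F3. The dianion of F2 (LiN(SiMe3)2 or NaH, THF, up to reflux) would be acylated at carbon by F3 to give 1-[3-allyl-5-methoxy-4-(methoxymethoxy)phenyl]-3-[2-hydroxy-4,6-bis(methoxymethoxy)phenyl]-2-methoxypropane-1,3-dione F4. HCl in methanol would then cyclodehydrate F4 and remove the three acetals to give 14; the allyl group is not at risk from this acid in the way a prenyl group would be.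

Step 4.
- What may go wrong: self-condensation of the enolate may outrun acylation, because the para-silyloxy aryl ester is only a moderate electrophile. Premature loss of the silyl group to methoxide would give an unreactive phenoxide ester, and retro-Claisen cleavage is possible if the quench is not kept buffered.
- Fallback (sets out from 6, returns at 10): 6 would be reduced (iBu2AlH, CH2Cl2, −78 °C) to [3-allyl-4-(tert-butyldimethylsilyloxy)-5-methoxyphenyl]methanol F5 and oxidised (MnO2, CH2Cl2) to 3-allyl-4-[(tert-butyldimethylsilyl)oxy]-5-methoxybenzaldehyde F6. Aldol addition of enolate 8 at −78 °C, which is fast and free of the self-condensation problem, would give ethyl 3-{3-allyl-4-[(tert-butyldimethylsilyl)oxy]-5-methoxyphenyl}-3-hydroxy-2-methoxypropanoate F7 as a mixture of diastereomers of no consequence. Dess–Martin oxidation would give 9, isolated this time, and Bu4NF/AcOH would give 10.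

Step 6.
- What may go wrong: hydride species formed as the catalyst decays may shift the allyl double bond into conjugation with ring B. The chelating, poorly soluble triphenol may slow catalyst turnover, so that conversion stops at a mixture with the crotyl-type intermediate or the homodimer.
- Fallback (sets out from 14, returns at 15): the substrate class is changed from free polyphenol to peracetate. Ac2O/pyridine with DMAP would give 2-[4-(acetyloxy)-3-allyl-5-methoxyphenyl]-3-methoxy-4-oxo-4H-chromene-5,7-diyl diacetate F8, which is soluble in CH2Cl2 and has no chelating hydroxyl. Cross-metathesis with 2-methyl-2-butene and the same catalyst RuCl2(H2IMes)(PCy3)(=CHPh) would give 2-[4-(acetyloxy)-3-methoxy-5-(3-methylbut-2-en-1-yl)phenyl]-3-methoxy-4-oxo-4H-chromene-5,7-diyl diacetate F9. Mild methanolysis (K2CO3, MeOH, rt) would release 15 without acid near the prenyl group.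

## Further compounds

F1 | step 5 | 2-methoxy-1-(2,4,6-trihydroxyphenyl)ethan-1-one | COCC(=O)c1c(O)cc(O)cc1O
F2 | step 5 | 1-[2-hydroxy-4,6-bis(methoxymethoxy)phenyl]-2-methoxyethan-1-one | COCC(=O)c1c(O)cc(OCOC)cc1OCOC
F3 | step 5 | methyl 3-allyl-5-methoxy-4-(methoxymethoxy)benzoate | COCOc1c(OC)cc(cc1CC=C)C(=O)OC
F4 | step 5 | 1-[3-allyl-5-methoxy-4-(methoxymethoxy)phenyl]-3-[2-hydroxy-4,6-bis(methoxymethoxy)phenyl]-2-methoxypropane-1,3-dione (racemic) | COCOc1cc(O)c(C(=O)C(OC)C(=O)c2cc(OC)c(OCOC)c(CC=C)c2)c(OCOC)c1
F5 | step 4 | [3-allyl-4-(tert-butyldimethylsilyloxy)-5-methoxyphenyl]methanol | OCc1cc(OC)c(O[Si](C)(C)C(C)(C)C)c(CC=C)c1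
F6 | step 4 | 3-allyl-4-[(tert-butyldimethylsilyl)oxy]-5-methoxybenzaldehyde | O=Cc1cc(OC)c(O[Si](C)(C)C(C)(C)C)c(CC=C)c1
F7 | step 4 | ethyl 3-{3-allyl-4-[(tert-butyldimethylsilyl)oxy]-5-methoxyphenyl}-3-hydroxy-2-methoxypropanoate (mixture of racemic diastereomers) | CCOC(=O)C(OC)C(O)c1cc(OC)c(O[Si](C)(C)C(C)(C)C)c(CC=C)c1
F8 | step 6 | 2-[4-(acetyloxy)-3-allyl-5-methoxyphenyl]-3-methoxy-4-oxo-4H-chromene-5,7-diyl diacetate | COc1cc(-c2oc3cc(OC(C)=O)cc(OC(C)=O)c3c(=O)c2OC)cc(CC=C)c1OC(C)=O
F9 | step 6 | 2-[4-(acetyloxy)-3-methoxy-5-(3-methylbut-2-en-1-yl)phenyl]-3-methoxy-4-oxo-4H-chromene-5,7-diyl diacetate | COc1cc(-c2oc3cc(OC(C)=O)cc(OC(C)=O)c3c(=O)c2OC)cc(CC=C(C)C)c1OC(C)=O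
A1 | alternative 1 | 1-methoxy-6-methylhept-5-en-2-one | COCC(=O)CCC=C(C)C
A2 | alternative 1 | ethyl diformylacetate (ethyl 2-formyl-3-oxopropanoate) | CCOC(=O)C(C=O)C=O
A3 | alternative 1 | ethyl 4-hydroxy-3-methoxy-5-(3-methylbut-2-en-1-yl)benzoate | CCOC(=O)c1cc(OC)c(O)c(CC=C(C)C)c1
A4 | alternative 2 | methyl (8Z)-8-methoxy-9-[3-methoxy-4-(methoxymethoxy)-5-(3-methylbut-2-en-1-yl)phenyl]-3,5,7-trioxonon-8-enoate | CO/C(=C\c1cc(OC)c(OCOC)c(CC=C(C)C)c1)C(=O)CC(=O)CC(=O)CC(=O)OC
A5 | alternative 2 | (Z)-2-methoxy-3-[3-methoxy-4-(methoxymethoxy)-5-(3-methylbut-2-en-1-yl)phenyl]-1-(2,4,6-trihydroxyphenyl)prop-2-en-1-one | CO/C(=C\c1cc(OC)c(OCOC)c(CC=C(C)C)c1)C(=O)c1c(O)cc(O)cc1O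
A6 | alternative 3 | 2-(2-diazoacetyl)-5-methoxy-6-{3-methoxy-5-(3-methylbut-2-en-1-yl)-4-[(triisopropylsilyl)oxy]phenyl}-4H-pyran-4-one | [N-]=[N+]=CC(=O)c1cc(=O)c(OC)c(-c2cc(OC)c(O[Si](C(C)C)(C(C)C)C(C)C)c(CC=C(C)C)c2)o1
A7 | alternative 3 | (ethynyloxy)triisopropylsilane | C#CO[Si](C(C)C)(C(C)C)C(C)C
A8 | alternative 3 | 5-hydroxy-3-methoxy-2-{3-methoxy-5-(3-methylbut-2-en-1-yl)-4-[(triisopropylsilyl)oxy]phenyl}-7-[(triisopropylsilyl)oxy]-4H-chromen-4-one | COc1cc(-c2oc3cc(O[Si](C(C)C)(C(C)C)C(C)C)cc(O)c3c(=O)c2OC)cc(CC=C(C)C)c1O[Si](C(C)C)(C(C)C)C(C)C
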